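The runs are calculated for substances that don't exist; noise was put on by code.

I was to read the flask at 4.0 min, the moment its reagent dose ended, so the thing to watch was the free reagent concentration R, not the charge.

| setting | red | teal | flask |
|---|---|---|---|
| substrate | 10 mM | 15 mM | 20 mM |
| reagent | 3 equiv (fed, over 4.0 min) | 3 equiv (fed, over 4.0 min) | 3.00 equiv (fed, over 4.0 min) |
| remark | run made earlier | run made earlier |  |
| time |  |  | 4.0 min |

- red (time / min: substrate / %, mono adduct / %): 0.667: 94.6, 6.5; 1.33: 79.8, 19.1; 2.00: 59.7, 32.5; 2.50: 47.6, 37.9; 3.00: 37.0, 42.2
- teal (time / min: substrate / %, mono adduct / %): 0.250: 98.0, 0.7; 0.833: 88.1, 14.0; 1.33: 70.0, 24.3; 2.50: 36.8, 42.4; 3.00: 24.5, 41.5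

(scatter of a reading: 1 percentage point)

- what was read earlier has a scatter of 1 percentage point, one standard deviation

- how much substrate there is at 4.0 min, in percent of the substrate charged
- how much mono adduct there is at 4.0 min, in percent of the substrate charged
- how much double product there is at 4.0 min, in percent of the substrate charged

I took the main step as first order in substrate and in R, so that k·R, with k its rate constant, acted as a pseudo-first-order constant that changed during the dose. The logarithm of charged over remaining substrate then equals k·θ, where θ, the exposure, is the area under R against time. Under a steady dose I drew that area as a triangle: half of R at the reading, times the time. R at a reading was the dose so far less the uptake, with one reagent in a mono adduct and two in a double product, and double product taken as what the balance lacked. At 3.00 min this gave k of 46.9 M⁻¹ min⁻¹ in the red run and 54.1 M⁻¹ min⁻¹ in the teal run, and I used 50.5 M⁻¹ min⁻¹.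

With no reagent consumed, the flask's θ would have been 7.20 M·s, leaving 0.233% substrate. With the main step taking one reagent per substrate, my θ came down to 4.80 M·s and my substrate went up to 1.76%. Then I added the second step. At 3.00 min, uptake per substrate converted read 1.33 in the red run and 1.45 in the teal run, higher at the higher concentration, and the same rise again, for the next equal step in concentration, gave 1.57 for the flask, a figure from that reading time which I carried unchanged to 4.0 min. That left the exposure, the area under free reagent against time, at 3.43 M·s. My reckoning was 5.56% substrate, 62.6% double product and 31.8% mono adduct.

The forecast, grounded on “Free reagent is fed minus consumed”, gave 6.3% substrate, 25% mono adduct and 68.7% double product.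

The flask gave 7.07% substrate, 27.4% mono adduct and 54.6% double product. My double product stood 8 percentage points higher, and the three fall short of the charge by the over-reaction product, 10.9%.

    reagent + mono adduct → over-reaction product (k = 5.19 M⁻¹ min⁻¹)
    substrate + reagent → mono adduct (k = 42.8 M⁻¹ min⁻¹)
    reagent + mono adduct → double product (k = 26.0 M⁻¹ min⁻¹)

The flask was not at rest at 4.0 min: the half-life of mono adduct by its conversion into double product was then 0.94 min, short against that time. By 40.0 min, substrate stood at 0%, mono adduct at 0%, double product at 83.4%, over-reaction product at 16.6%, and free reagent had gone from 47.2% to 33.3% of its charge. That last level, held over the added time, gives 43.2 M·s of exposure against my 3.43 M·s during the dose.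

With 12.0 equiv of reagent in the same flask, my triangle, with each substrate taking two reagent, gives θ of 24.0 M·s, so my k·θ is 20.2, and I reckon 83.3% of the reagent free. The computed flask held 0% substrate and 83.3% reagent.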